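## Structural features

- The target is a 3-hydroxyisoflavanone: a chroman-4-one (ring A fused to the pyranone ring C) whose C3 carries both ring B and a tertiary hydroxyl.
- C3 is the only stereocentre, (R). It is quaternary, benzylic and α to the C4 ketone, so no neighbouring centre can relay to it and a reagent or catalyst must set it.
- Ring A is a phloroglucinol unit (O1, 5-OH, 7-OH) with a prenyl group at C6. Ring B is contiguously tetrasubstituted: C1' on C3, 2'-OMe, 3'-prenyl, 4'-OH.
- Fragile elements are the ortho-prenylphenol motifs (6-prenyl between 5-OH and 7-OH, 3'-prenyl next to 4'-OH), which close to chromans in protic acid and do not survive hydrogenolysis, and the tertiary benzylic α-ketol at C3, which can ionise or undergo an α-ketol shift.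
- The real difficulty is the C3–C1' bond, which joins a fully substituted carbinol carbon to an arene carbon flanked by a methoxy group, within the 1,2,3,4-pattern of ring B.
- The key step turns this around by growing ring B on C3. C1' begins as a diazo carbon already bonded to C3, C4' as an enone carbonyl carbon, C5' and C6' as its vinyl group, and C2' and C3' as the carbons of a methoxyalkyne that carries the prenyl chain.
- Because C3 bears no hydrogen, the 1,2-hydride shift that usually competes in substituted diazo ketones is impossible, and the symmetry of ring A makes the later closure of ring C regiochemically trivial.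

## Logic of the disconnections

**35 from 32.** The last cut removes two acetal groups from O5 and O7 and a silyl group from O3. These masks are needed because the route uses strong bases and organolithiums. The acetals are kept on ring A because they direct the lithiation that places the C6 prenyl group; the tertiary oxygen carries a silyl ether instead of an acetal so that fluoride can remove it. The forward step must work without protic acid.

**32 from 30.** The C4–C4a bond is cut. Closing the ketone last lets ring A enter as a plain aryl ether. The closure is made anionic (aryl bromide to aryllithium, then attack on the ester) and not through an acylium ion, because an acylium carbon bearing a silyloxy group and an electron-rich aryl group would be expected to lose carbon monoxide. This requires a bromine on ring A ortho to the ether oxygen; since both ortho positions are equivalent, its placement is unambiguous. The forward step needs halogen–lithium exchange to outrun attack on the ester.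

**30 from 22 and 25.** Four bonds of ring B are cut: C1'–C6', C1'–C2', C3'–C4' and C4'–C5'. This replaces the tetrasubstituted arene by a diazo enone and an ynol ether, and the C3–C1' bond becomes an ordinary C–C bond to a diazo carbon. In the four-membered intermediate 27 the vinyl group sits on the sp3 ring carbon (a 4-vinylcyclobut-2-en-1-one), which is what lets ring opening place it at the diene terminus. Compound 22 carries three spectator refinements: the ring A bromine, the silyl ether on O3, and no hydrogen on C3. The forward step needs the Wolff shift to beat other carbene pathways, and light that only the diazo enone absorbs.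

**25 from 23 and 4.** The C(sp)–CH2 bond is cut, giving a methoxyacetylide and an allylic bromide. The forward alkylation must occur at the primary carbon.

**22 from 19, then 19 from 17 and 18, then 17 from 16.** The diazo group is removed first; 19 can be enolised on one side only, so the transfer is regiospecific. The acyl–vinyl bond is cut next, back to a thioester and a vinyl donor, which avoids a separate methylenation sequence on a methyl ketone. The O–Si bond is cut last; the hydroxyl must be protected before the vinyl ketone exists, otherwise retro-aldol cleavage or oxa-Michael closure would follow.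

**16 from 11 and 14; 14 from 12.** The bond between C3 and the carbon that becomes C1' is cut as an aldol bond. The hindered aryl–C3 bond is therefore made as an addition to a ketone long before ring B exists, and the same step sets the stereocentre. The forward step needs a catalyst that binds the two adjacent carbonyls of 11 and shields one face.

**11 from 10; 10 from 8 and 9.** The ketone is taken back to a secondary alcohol and the aryl ether O–CH2 bond is cut to a phenol and an epoxy ester. The epoxide must open at its unsubstituted carbon.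

**8 from 7, 6, 3 and 4; 3 from 2; 2 from 1.** The C–Br bond, the silyl ether and the C6–prenyl bond are cut in turn. The prenyl group enters by lithiation between the two acetal oxygens, which requires the third oxygen to be blocked by a non-directing group. The two acetals come from a statistical protection of a symmetric triphenol.

## Other disconnections considered

**Alternative 1:** The cut is at the two aryl–prenyl bonds (C6–CH2 and C3'–CH2). In the forward direction, heating the bis(2-methylbut-3-en-2-yl) ether A2 would trigger two aromatic Claisen shifts, from O5 to C6 and from O2' to C3', giving A1.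
- In its favour: both acid-sensitive prenyl groups arrive at the very end. This is better than the chosen plan, which carries the ring A prenyl group through thirteen steps. Regiochemistry is structural, since C4a and C1' block the other ortho positions. The sigmatropic step is as predictable as the pericyclic cascade of the chosen plan.
- Against it: it builds no ring and leaves the two real problems, the C3 stereocentre and the C3–C1' bond, to other chemistry. Two tertiary allyl ethers must be placed on hindered phenols, one of them the hydrogen-bonded 5-OH. Heat acts on a tertiary α-ketol. A1 still needs selective methylation of 2'-OH beside 5-OH and the tertiary hydroxyl, and then acetal removal.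
- Step economy: the key step forms two bonds where the chosen one forms four, and the ether preparation and the methylation add steps, so the total would be longer.

**Alternative 2:** The cut is at C4a–C5 and C8–C8a of ring A. In the forward direction, diene A5 and bromoalkynone A4 would combine in a [4+2] cycloaddition and lose methanol to give A3.
- In its favour: the 5,7-dioxygenation and the C6 prenyl group are written into an acyclic diene, so no statistical protection of a symmetric triphenol is needed, which is better than step 1 of the chosen plan. The bromine for the later C–O closure arrives without an electrophilic bromination next to a prenyl group, which is also better. Convergence is equal.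
- Against it: A4 already contains ring B and the stereocentre, so the hindered C3–C1' bond must be made by addition or coupling, which the chosen plan avoids. Bromoalkynones are labile, and highly oxygenated dienes may give open-chain conjugate adducts instead of the ring. After A3, the acetonide must be removed and ring C closed by aryl C–O coupling in the presence of two free phenols, which costs protection steps and an acidic operation.
- Overall: the mechanism is less certain and the sequence after the key step is longer.

**Alternative 3:** The cut is at O1–C8a and C4–C4a. In the forward direction, fluoride would release an aryne from silyl triflate A7; the primary alkoxide of A8 would add at C8a and the resulting C4a anion would attack the ester, giving A6.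
- In its favour: ring C closes in one mild step without acid or organolithium. This is better than the chosen plan, which makes the ether early and the ketone late in two separate operations. The regiochemistry, directed by the C5 oxygen, is as predictable as the bromine-defined closure of the chosen plan.
- Against it: the alkoxide of A8 is that of a β-hydroxy ester with a quaternary α-carbon and can lose formaldehyde by retro-aldol cleavage. The aryl anion may be protonated before it acylates. A7 is a pentasubstituted benzene needing several steps. A8 again requires the C3–C1' bond and the stereocentre by other means. Four acetals, one on a tertiary oxygen, must be removed at the end.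
- Overall: equal or better for the ring C closure itself, worse for ring B and for the final deprotection.

Key step: step 14

## Remarks before the steps

- Assumption: in step 9 the catalyst is taken to shield the same face of the chelated keto ester as with simple pyruvate esters (attack on the si face, which here corresponds to R). If the sense proved opposite, the (R,R)-ligand would be used.
- Methyl glycidate is used as the racemate because its stereocentre is oxidised away in step 7.
- Abbreviations: MOM = methoxymethyl; prenyl = 3-methylbut-2-en-1-yl; TES = triethylsilyl; ArA = 2-bromo-3,5-bis(methoxymethoxy)-4-(3-methylbut-2-en-1-yl)phenyl; t-Bu-box = 2,2'-(propane-2,2-diyl)bis[(4S)-4-tert-butyl-4,5-dihydro-1,3-oxazole]; DMPU = 1,3-dimethyl-1,3-diazinan-2-one.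

## Route

Step 1
Reactants: 1 phloroglucinol (benzene-1,3,5-triol)
Product: 2 3,5-bis(methoxymethoxy)phenol
Conditions: MOMCl (2.0 equiv), i-Pr2NEt, DMF, 0 °C → rt
Reagents that add atoms: chloromethyl methyl ether, COCCl
Why: Base-mediated O-alkylation of a symmetric triphenol (Williamson-type acetal formation); with two equivalents the bis-ether should predominate and is separable from the mono- and tris-ethers, which can be recycled. MOM is chosen because these two acetals later direct the lithiation that places the prenyl group.

Step 2
Reactants: 2 3,5-bis(methoxymethoxy)phenol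
Product: 3 [3,5-bis(methoxymethoxy)phenoxy]tri(propan-2-yl)silane
Conditions: i-Pr3SiCl, imidazole, DMF, rt
Reagents that add atoms: chlorotri(propan-2-yl)silane, CC(C)[Si](Cl)(C(C)C)C(C)C
Why: Imidazole-promoted silylation of the remaining phenol; the bulky silyl ether blocks this oxygen, does not direct metalation and is remote from the carbon to be lithiated, so no silyl migration is expected.

Step 3
Reactants: 3 [3,5-bis(methoxymethoxy)phenoxy]tri(propan-2-yl)silane; 4 prenyl bromide (1-bromo-3-methylbut-2-ene)
Product: 6 [3,5-bis(methoxymethoxy)-4-(3-methylbut-2-en-1-yl)phenoxy]tri(propan-2-yl)silane, via aryllithium 5 (not isolated)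
Conditions: n-BuLi, THF, 0 °C; CuI (10 mol%), 4, −78 °C → rt
Reagents that add atoms: none
Why: Directed ortho-metalation at the carbon flanked by both acetal oxygens (doubly coordinated, most acidic C–H), then copper-catalysed allylic substitution; attack at the primary carbon of 4 is expected because the alternative would create a quaternary centre.

Step 4
Reactants: 6 [3,5-bis(methoxymethoxy)-4-(3-methylbut-2-en-1-yl)phenoxy]tri(propan-2-yl)silane
Product: 7 3,5-bis(methoxymethoxy)-4-(3-methylbut-2-en-1-yl)phenol
Conditions: Bu4NF, THF, 0 °C; aq NH4Cl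
Reagents that add atoms: none
Why: Fluoride-induced cleavage of the aryl silyl ether, driven by Si–F bond formation; MOM ethers and the prenyl group are inert to Bu4NF.

Step 5
Reactants: 7 3,5-bis(methoxymethoxy)-4-(3-methylbut-2-en-1-yl)phenol
Product: 8 2-bromo-3,5-bis(methoxymethoxy)-4-(3-methylbut-2-en-1-yl)phenol
Conditions: NBS (1.0 equiv), CH2Cl2, −78 °C, dark
Reagents that add atoms: N-bromosuccinimide, O=C1CCC(=O)N1Br
Why: Electrophilic aromatic bromination of a phenol; the only free ring positions (C2 and C6) are equivalent, and the hydroxyl is para to the prenyl group, so bromo-etherification is impossible and the very electron-rich ring should react far faster than the trisubstituted alkene at −78 °C. One equivalent of NBS limits double bromination.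

Step 6
Reactants: 8 2-bromo-3,5-bis(methoxymethoxy)-4-(3-methylbut-2-en-1-yl)phenol; 9 methyl glycidate (racemic methyl oxirane-2-carboxylate)
Product: 10 methyl 3-(ArA-oxy)-2-hydroxypropanoate (racemic)
Conditions: CsF (0.2 equiv), DMF, 60 °C
Reagents that add atoms: none
Why: Fluoride-catalysed addition of a phenol to an epoxide, an SN2 opening at the unsubstituted carbon remote from the ester; 9 can be racemic because its carbinol centre is oxidised away in step 7.

Step 7
Reactants: 10 methyl 3-(ArA-oxy)-2-hydroxypropanoate
Product: 11 methyl 3-(ArA-oxy)-2-oxopropanoate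
Conditions: Dess–Martin periodinane, CH2Cl2, rt
Reagents that add atoms: none
Why: Dess–Martin oxidation of a secondary α-hydroxy ester to the α-keto ester under near-neutral conditions that leave MOM ethers, bromide and prenyl untouched; 11 is dried azeotropically and used at once because 1,2-dicarbonyl compounds hydrate readily.

Step 8
Reactants: 12 S-ethyl ethanethioate
Product: 14 {[1-(ethylsulfanyl)ethenyl]oxy}trimethylsilane, via lithium enolate 13 (not isolated)
Conditions: LiN(i-Pr)2, THF, −78 °C; Me3SiCl
Reagents that add atoms: chlorotrimethylsilane, C[Si](C)(C)Cl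
Why: Kinetic deprotonation of the thioester and O-silylation of the lithium enolate, the standard preparation of a thioester silyl ketene acetal.

Step 9
Reactants: 11 methyl 3-(ArA-oxy)-2-oxopropanoate; 14 {[1-(ethylsulfanyl)ethenyl]oxy}trimethylsilane
Product: 16 methyl (2R)-2-[(ArA-oxy)methyl]-4-(ethylsulfanyl)-2-hydroxy-4-oxobutanoate, via trimethylsilyl ether 15 (not isolated)
Conditions: Cu(OTf)2 (10 mol%), (S,S)-t-Bu-box (11 mol%), THF, −78 °C; 1 M HCl, 0 °C
Reagents that add atoms: none
Why: Enantioselective Mukaiyama aldol addition to an α-keto ester under chiral Lewis acid catalysis: 11 binds divalent copper through its two adjacent carbonyl oxygens in a square-planar chelate, one tert-butyl group of the ligand blocks one face, and 14 attacks the open (si) face of the ketone, which gives the (R) carbinol and, after silyl transfer and mild acid work-up, 16. This step makes the bond that becomes C3–C1' and sets the only stereocentre.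

Step 10
Reactants: 16 methyl (2R)-2-[(ArA-oxy)methyl]-4-(ethylsulfanyl)-2-hydroxy-4-oxobutanoate
Product: 17 methyl (2R)-2-[(ArA-oxy)methyl]-4-(ethylsulfanyl)-4-oxo-2-[(triethylsilyl)oxy]butanoate
Conditions: Et3SiOTf, 2,6-lutidine, CH2Cl2, −78 °C
Reagents that add atoms: triethylsilyl trifluoromethanesulfonate, CC[Si](CC)(CC)OS(=O)(=O)C(F)(F)F
Why: Silylation of a hindered tertiary alcohol with a silyl triflate and a non-nucleophilic base; the ether prevents retro-aldol cleavage under the later strong base and oxa-Michael closure onto the vinyl ketone, and it is removable with fluoride. Low temperature keeps the aryl MOM ethers out of reach of the silyl triflate.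

Step 11
Reactants: 17 methyl (2R)-2-[(ArA-oxy)methyl]-4-(ethylsulfanyl)-4-oxo-2-[(triethylsilyl)oxy]butanoate; 18 tributyl(ethenyl)stannane
Product: 19 methyl (2R)-2-[(ArA-oxy)methyl]-4-oxo-2-[(triethylsilyl)oxy]hex-5-enoate
Conditions: Pd2(dba)3 (2.5 mol%), P(2-furyl)3 (10 mol%), CuO2PPh2 (1.3 equiv), THF, 40 °C
Reagents that add atoms: none
Why: Liebeskind–Srogl-type ketone synthesis (thioester–organostannane coupling catalysed by zerovalent palladium and mediated by a monovalent copper phosphinate) under neutral, base-free conditions; the vinyl ketone is installed in one step with no regiochemical ambiguity. The doubly ortho-oxygenated, electron-rich aryl bromide should undergo oxidative addition much more slowly than the copper-activated thioester at 40 °C.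

Step 12
Reactants: 19 methyl (2R)-2-[(ArA-oxy)methyl]-4-oxo-2-[(triethylsilyl)oxy]hex-5-enoate
Product: 22 methyl (2R)-2-[(ArA-oxy)methyl]-3-diazo-4-oxo-2-[(triethylsilyl)oxy]hex-5-enoate, via lithium dienolate 20 (not isolated), via trifluoroacetyl ketone 21 (not isolated)
Conditions: LiN(SiMe3)2, THF, −78 °C; CF3CO2CH2CF3; dilute HCl wash; then 4-AcNHC6H4SO2N3, Et3N, H2O, MeCN, rt
Reagents that add atoms: 4-acetamidobenzenesulfonyl azide, CC(=O)Nc1ccc(cc1)S(=O)(=O)N=[N+]=[N-]
Why: Detrifluoroacetylative diazo transfer: the enone can be enolised only on the C3 side, the lithium dienolate is C-acylated by the trifluoroethyl ester, and the activated 1,3-diketone accepts the diazo group from the sulfonyl azide with loss of the trifluoroacetyl group as the sulfonamide. This is the standard entry to α'-diazo enones, which cannot be made from enoyl chlorides and diazoalkanes.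

Step 13
Reactants: 23 chloroacetaldehyde dimethyl acetal (2-chloro-1,1-dimethoxyethane); 4 prenyl bromide
Product: 25 1-methoxy-5-methylhex-4-en-1-yne, via lithium methoxyacetylide 24 (not isolated)
Conditions: n-BuLi, Et2NH (3.1 equiv LiNEt2), THF, 0 °C; 4, DMPU, −78 °C → rt
Reagents that add atoms: none
Why: Threefold base treatment of a chloroacetal (two eliminations and a deprotonation) gives the lithium alkoxyacetylide, which is alkylated in the same flask; SN2 attack at the primary carbon of 4 is expected in the dipolar cosolvent.

Step 14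
Reactants: 22 methyl (2R)-2-[(ArA-oxy)methyl]-3-diazo-4-oxo-2-[(triethylsilyl)oxy]hex-5-enoate; 25 1-methoxy-5-methylhex-4-en-1-yne
Product: 30 methyl (2R)-3-(ArA-oxy)-2-[4-hydroxy-2-methoxy-3-(3-methylbut-2-en-1-yl)phenyl]-2-[(triethylsilyl)oxy]propanoate, via vinylketene 26 (not isolated), via cyclobutenone 27 (not isolated), via dienylketene 28 (not isolated), via cyclohexadienone 29 (not isolated)
Conditions: 25 (2 equiv), hν (365 nm), degassed ClCH2CH2Cl, 20 °C; then 80 °C
Reagents that add atoms: none
Why: Near-UV excitation of 22 expels N2 and the vinyl group migrates from the carbonyl carbon to the diazo carbon (Wolff rearrangement), giving vinylketene 26; C3 carries no hydrogen, so the 1,2-hydride shift usual for substituted diazo ketones cannot compete. The ketene C=C then adds to ynol ether 25 in a [2+2] step in which the nucleophilic alkyne carbon (the one bearing the prenyl chain) bonds to the ketene carbonyl carbon, giving the 4-vinylcyclobut-2-en-1-one 27. Reversible 4π electrocyclic opening of 27, with the bulky C3 substituent preferring outward rotation, gives the (Z)-dienylketene 28, which closes ring B by a thermal disrotatory 6π electrocyclisation to dienone 29 and tautomerises to phenol 30. This is the photochemical Wolff variant of the Danheiser benzannulation of α-diazo enones with alkoxyalkynes. Ring B is the only ring closed, by 6π electrocyclisation, and the new bonds are C1'–C6', C1'–C2', C3'–C4' and C4'–C5'. No stereocentre is created: the quaternary ring carbon of 27 is transient and C3 is a spectator with no pathway to epimerise. The needed regiochemistry (prenyl between the new hydroxyl and the methoxy group) follows from the polarisation of 25, and 365 nm light is chosen because only the diazo enone absorbs there, which spares the aryl bromide and the aryl ethers.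

Step 15
Reactants: 30 methyl (2R)-3-(ArA-oxy)-2-[4-hydroxy-2-methoxy-3-(3-methylbut-2-en-1-yl)phenyl]-2-[(triethylsilyl)oxy]propanoate
Product: 32 (3R)-3-[4-hydroxy-2-methoxy-3-(3-methylbut-2-en-1-yl)phenyl]-5,7-bis(methoxymethoxy)-6-(3-methylbut-2-en-1-yl)-3-[(triethylsilyl)oxy]-2,3-dihydro-4H-chromen-4-one, via aryllithium 31 (not isolated)
Conditions: t-BuLi (3.0 equiv), THF, −78 → −20 °C; aq NH4Cl
Reagents that add atoms: none
Why: Parham cyclisation: after deprotonation of the phenol, bromine–lithium exchange gives the aryllithium at the future C4a, which attacks the ester in a 6-exo-trig acyl substitution and closes ring C as the ketone. Anionic closure avoids an acylium ion, which with an α-silyloxy and an electron-rich α-aryl group would be expected to lose carbon monoxide, and it uses no acid near the prenyl groups.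

Step 16
Reactants: 32 (3R)-3-[4-hydroxy-2-methoxy-3-(3-methylbut-2-en-1-yl)phenyl]-5,7-bis(methoxymethoxy)-6-(3-methylbut-2-en-1-yl)-3-[(triethylsilyl)oxy]-2,3-dihydro-4H-chromen-4-one
Product: 35 (3R)-3,5,7-trihydroxy-3-[4-hydroxy-2-methoxy-3-(3-methylbut-2-en-1-yl)phenyl]-6-(3-methylbut-2-en-1-yl)-2,3-dihydro-4H-chromen-4-one (CNP0157505.1), via tris(trimethylsilyl) ether 33 (not isolated), via triethylsilyl ether 34 (not isolated)
Conditions: Me3SiOTf, 2,2'-bipyridyl, MeCN, 0 °C → rt; H2O; then Bu4NF, AcOH, THF, 0 °C
Reagents that add atoms: none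
Why: The silyl triflate–bipyridyl pair converts aryl MOM ethers into aryl trimethylsilyl ethers that hydrolyse on adding water, and buffered fluoride then cleaves the tertiary triethylsilyl ether. No protic acid is used, so closure of the prenyl groups onto the neighbouring phenols and ionisation of the tertiary benzylic carbinol are avoided.

## Compound list

1 | phloroglucinol | Oc1cc(O)cc(O)c1 | starting material
2 | 3,5-bis(methoxymethoxy)phenol | COCOc1cc(O)cc(OCOC)c1 | intermediate
3 | [3,5-bis(methoxymethoxy)phenoxy]tri(propan-2-yl)silane | COCOc1cc(OCOC)cc(O[Si](C(C)C)(C(C)C)C(C)C)c1 | intermediate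
4 | prenyl bromide (1-bromo-3-methylbut-2-ene) | CC(C)=CCBr | starting material
5 | [2,6-bis(methoxymethoxy)-4-{[tri(propan-2-yl)silyl]oxy}phenyl]lithium | [Li]c1c(OCOC)cc(O[Si](C(C)C)(C(C)C)C(C)C)cc1OCOC | intermediate (not isolated)
6 | [3,5-bis(methoxymethoxy)-4-(3-methylbut-2-en-1-yl)phenoxy]tri(propan-2-yl)silane | COCOc1cc(O[Si](C(C)C)(C(C)C)C(C)C)cc(OCOC)c1CC=C(C)C | intermediate
7 | 3,5-bis(methoxymethoxy)-4-(3-methylbut-2-en-1-yl)phenol | COCOc1cc(O)cc(OCOC)c1CC=C(C)C | intermediate
8 | 2-bromo-3,5-bis(methoxymethoxy)-4-(3-methylbut-2-en-1-yl)phenol | COCOc1cc(O)c(Br)c(OCOC)c1CC=C(C)C | intermediate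
9 | methyl glycidate (racemic methyl oxirane-2-carboxylate) | COC(=O)C1CO1 | starting material
10 | methyl 3-[2-bromo-3,5-bis(methoxymethoxy)-4-(3-methylbut-2-en-1-yl)phenoxy]-2-hydroxypropanoate (racemic) | COC(=O)C(O)COc1cc(OCOC)c(CC=C(C)C)c(OCOC)c1Br | intermediate
11 | methyl 3-[2-bromo-3,5-bis(methoxymethoxy)-4-(3-methylbut-2-en-1-yl)phenoxy]-2-oxopropanoate | COC(=O)C(=O)COc1cc(OCOC)c(CC=C(C)C)c(OCOC)c1Br | intermediate
12 | S-ethyl ethanethioate | CCSC(C)=O | starting material
13 | lithium 1-(ethylsulfanyl)ethenolate | [Li]OC(=C)SCC | intermediate (not isolated)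
14 | {[1-(ethylsulfanyl)ethenyl]oxy}trimethylsilane | C=C(O[Si](C)(C)C)SCC | intermediate
15 | methyl (2R)-2-[(ArA-oxy)methyl]-4-(ethylsulfanyl)-4-oxo-2-[(trimethylsilyl)oxy]butanoate | CCSC(=O)C[C@@](C(=O)OC)(O[Si](C)(C)C)COc1cc(OCOC)c(CC=C(C)C)c(OCOC)c1Br | intermediate (not isolated)
16 | methyl (2R)-2-[(ArA-oxy)methyl]-4-(ethylsulfanyl)-2-hydroxy-4-oxobutanoate | CCSC(=O)C[C@@](C(=O)OC)(O)COc1cc(OCOC)c(CC=C(C)C)c(OCOC)c1Br | intermediate
17 | methyl (2R)-2-[(ArA-oxy)methyl]-4-(ethylsulfanyl)-4-oxo-2-[(triethylsilyl)oxy]butanoate | CCSC(=O)C[C@@](C(=O)OC)(O[Si](CC)(CC)CC)COc1cc(OCOC)c(CC=C(C)C)c(OCOC)c1Br | intermediate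
18 | tributyl(ethenyl)stannane | C=C[Sn](CCCC)(CCCC)CCCC | starting material
19 | methyl (2R)-2-[(ArA-oxy)methyl]-4-oxo-2-[(triethylsilyl)oxy]hex-5-enoate | C=CC(=O)C[C@@](C(=O)OC)(O[Si](CC)(CC)CC)COc1cc(OCOC)c(CC=C(C)C)c(OCOC)c1Br | intermediate
20 | lithium dienolate of 19 (lithium (2R)-derived hexa-3,5-dien-4-olate) | C=CC(O[Li])=C[C@@](C(=O)OC)(O[Si](CC)(CC)CC)COc1cc(OCOC)c(CC=C(C)C)c(OCOC)c1Br | intermediate (not isolated)
21 | methyl (2R)-2-[(ArA-oxy)methyl]-4-oxo-3-(trifluoroacetyl)-2-[(triethylsilyl)oxy]hex-5-enoate (C3 epimers and enol) | C=CC(=O)C(C(=O)C(F)(F)F)[C@@](C(=O)OC)(O[Si](CC)(CC)CC)COc1cc(OCOC)c(CC=C(C)C)c(OCOC)c1Br | intermediate (not isolated)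
22 | methyl (2R)-2-[(ArA-oxy)methyl]-3-diazo-4-oxo-2-[(triethylsilyl)oxy]hex-5-enoate | C=CC(=O)C(=[N+]=[N-])[C@@](C(=O)OC)(O[Si](CC)(CC)CC)COc1cc(OCOC)c(CC=C(C)C)c(OCOC)c1Br | intermediate
23 | chloroacetaldehyde dimethyl acetal | COC(CCl)OC | starting material
24 | (methoxyethynyl)lithium | [Li]C#COC | intermediate (not isolated)
25 | 1-methoxy-5-methylhex-4-en-1-yne | COC#CCC=C(C)C | intermediate
26 | methyl (2R)-2-[(ArA-oxy)methyl]-3-(oxomethylidene)-2-[(triethylsilyl)oxy]pent-4-enoate | O=C=C(C=C)[C@@](C(=O)OC)(O[Si](CC)(CC)CC)COc1cc(OCOC)c(CC=C(C)C)c(OCOC)c1Br | intermediate (not isolated)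
27 | methyl (2R)-3-(ArA-oxy)-2-[1-ethenyl-2-methoxy-3-(3-methylbut-2-en-1-yl)-4-oxocyclobut-2-en-1-yl]-2-[(triethylsilyl)oxy]propanoate (ring carbon epimers) | O=C1C(CC=C(C)C)=C(OC)C1(C=C)[C@@](C(=O)OC)(O[Si](CC)(CC)CC)COc1cc(OCOC)c(CC=C(C)C)c(OCOC)c1Br | intermediate (not isolated)
28 | methyl (2R,3Z)-2-[(ArA-oxy)methyl]-3-ethenyl-4-methoxy-8-methyl-5-(oxomethylidene)-2-[(triethylsilyl)oxy]nona-3,7-dienoate | O=C=C(CC=C(C)C)/C(OC)=C(\C=C)[C@@](C(=O)OC)(O[Si](CC)(CC)CC)COc1cc(OCOC)c(CC=C(C)C)c(OCOC)c1Br | intermediate (not isolated)
29 | methyl (2R)-3-(ArA-oxy)-2-[6-methoxy-5-(3-methylbut-2-en-1-yl)-4-oxocyclohexa-1,5-dien-1-yl]-2-[(triethylsilyl)oxy]propanoate | O=C1CC=C(C(OC)=C1CC=C(C)C)[C@@](C(=O)OC)(O[Si](CC)(CC)CC)COc1cc(OCOC)c(CC=C(C)C)c(OCOC)c1Br | intermediate (not isolated)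
30 | methyl (2R)-3-(ArA-oxy)-2-[4-hydroxy-2-methoxy-3-(3-methylbut-2-en-1-yl)phenyl]-2-[(triethylsilyl)oxy]propanoate | COc1c([C@@](C(=O)OC)(O[Si](CC)(CC)CC)COc2cc(OCOC)c(CC=C(C)C)c(OCOC)c2Br)ccc(O)c1CC=C(C)C | intermediate
31 | C-lithio, O-lithio derivative of 30 (lithium at the former C–Br carbon and on the phenol oxygen) | COc1c([C@@](C(=O)OC)(O[Si](CC)(CC)CC)COc2cc(OCOC)c(CC=C(C)C)c(OCOC)c2[Li])ccc(O[Li])c1CC=C(C)C | intermediate (not isolated)
32 | (3R)-3-[4-hydroxy-2-methoxy-3-(3-methylbut-2-en-1-yl)phenyl]-5,7-bis(methoxymethoxy)-6-(3-methylbut-2-en-1-yl)-3-[(triethylsilyl)oxy]-2,3-dihydro-4H-chromen-4-one | COc1c([C@@]2(O[Si](CC)(CC)CC)COc3cc(OCOC)c(CC=C(C)C)c(OCOC)c3C2=O)ccc(O)c1CC=C(C)C | intermediate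
33 | (3R)-3-{2-methoxy-3-(3-methylbut-2-en-1-yl)-4-[(trimethylsilyl)oxy]phenyl}-6-(3-methylbut-2-en-1-yl)-3-[(triethylsilyl)oxy]-5,7-bis[(trimethylsilyl)oxy]-2,3-dihydro-4H-chromen-4-one | COc1c([C@@]2(O[Si](CC)(CC)CC)COc3cc(O[Si](C)(C)C)c(CC=C(C)C)c(O[Si](C)(C)C)c3C2=O)ccc(O[Si](C)(C)C)c1CC=C(C)C | intermediate (not isolated)
34 | (3R)-5,7-dihydroxy-3-[4-hydroxy-2-methoxy-3-(3-methylbut-2-en-1-yl)phenyl]-6-(3-methylbut-2-en-1-yl)-3-[(triethylsilyl)oxy]-2,3-dihydro-4H-chromen-4-one | COc1c([C@@]2(O[Si](CC)(CC)CC)COc3cc(O)c(CC=C(C)C)c(O)c3C2=O)ccc(O)c1CC=C(C)C | intermediate (not isolated)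
35 | (3R)-3,5,7-trihydroxy-3-[4-hydroxy-2-methoxy-3-(3-methylbut-2-en-1-yl)phenyl]-6-(3-methylbut-2-en-1-yl)-2,3-dihydro-4H-chromen-4-one | COc1c([C@@]2(O)COc3cc(O)c(CC=C(C)C)c(O)c3C2=O)ccc(O)c1CC=C(C)C | target

## Step count and least certain steps

Total: 16 steps. Longest linear sequence: 14 steps (steps 1–7, 9–12 and 14–16, from phloroglucinol). Steps 8 and 13 are side branches.

**Step 14 (key step).** The most likely failure is slow bimolecular capture of ketene 26 by 25: the ketene carbon bears a fully substituted neighbour, so the [2+2] addition may lose to carbene insertion into nearby C–H bonds, to acylation of the product phenol by the ketene, or to slow photodegradation of the ynol ether during a long irradiation. The fallback separates light from cycloaddition.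
- Irradiating 22 in THF–water should give, by Wolff rearrangement and hydration, (3R)-3-[(ArA-oxy)methyl]-2-ethenyl-4-methoxy-4-oxo-3-[(triethylsilyl)oxy]butanoic acid F1.
- F1 is converted with 1-chloro-N,N,2-trimethylprop-1-en-1-amine into the acid chloride, (2R)-4-chloro-2-[(ArA-oxy)methyl]-3-ethenyl-4-oxo-2-[(triethylsilyl)oxy]butanoic acid methyl ester F2.
- Et3N in toluene with a large excess of 25, in the dark, regenerates ketene 26 from F2 by dehydrochlorination; warming to 90 °C completes the cascade and the sequence rejoins the route at 30.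

**Step 12.** The most likely failure is conjugate addition of the amide base or of the dienolate to the unhindered terminal enone (anionic oligomerisation), because deprotonation of the neopentyl-type C3 methylene is slow; β-elimination of the silyloxy group from the enolate is the second risk. The fallback avoids the lithium enolate.
- Soft enolisation of 19 with Me3SiOTf and Et3N should give methyl (2R)-2-[(ArA-oxy)methyl]-2-[(triethylsilyl)oxy]-4-[(trimethylsilyl)oxy]hexa-3,5-dienoate F3.
- F3 is acylated at C3 with trifluoroacetic anhydride and pyridine to give 21, which is treated with the same sulfonyl azide and Et3N to rejoin the route at 22.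

**Step 9.** The most likely failure is erosion of enantioselectivity, through competing coordination of the aryloxy and acetal oxygens to copper, or through enolisation of the 3-aryloxy keto ester and an uncatalysed background addition. The fallback changes both donor and activation mode.
- An enamine-type aldol of acetone with 11, using a proline-derived amide catalyst of the appropriate antipode, should give methyl (2R)-2-[(ArA-oxy)methyl]-2-hydroxy-4-oxopentanoate F4.
- Silylation (Et3SiOTf, 2,6-lutidine) gives methyl (2R)-2-[(ArA-oxy)methyl]-4-oxo-2-[(triethylsilyl)oxy]pentanoate F5.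
- Kinetic enolisation at the methyl group with LiN(SiMe3)2 and trapping with dimethyl(methylidene)ammonium iodide gives the Mannich base methyl (2R)-2-[(ArA-oxy)methyl]-6-(dimethylamino)-4-oxo-2-[(triethylsilyl)oxy]hexanoate F6.
- Quaternisation with MeI and elimination with NaHCO3 rejoin the route at 19.

**Step 15.** The most likely failure is protonation of the aryllithium before it reaches the hindered ester, giving a debrominated open-chain ester, or a second addition of t-BuLi to the ketone once the tetrahedral intermediate collapses. The fallback uses the classical carboxylate form of the Parham cyclisation.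
- Saponification of 30 (LiOH, THF–water, or Me3SnOH) gives (2R)-3-(ArA-oxy)-2-[4-hydroxy-2-methoxy-3-(3-methylbut-2-en-1-yl)phenyl]-2-[(triethylsilyl)oxy]propanoic acid F7.
- F7 with t-BuLi (4 equiv) at −78 °C forms the aryllithium, which adds to the lithium carboxylate; the resulting geminal dialkoxide cannot collapse before the quench, and work-up rejoins the route at 32.

**Step 11.** The most likely failure is competing oxidative addition of zerovalent palladium into the aryl C–Br bond, or conjugate addition of the thiolate by-product to the new vinyl ketone. The fallback is palladium-free.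
- Aminolysis of thioester 17 with MeNHOMe·HCl and i-PrMgCl gives methyl (2R)-2-[(ArA-oxy)methyl]-4-[methoxy(methyl)amino]-4-oxo-2-[(triethylsilyl)oxy]butanoate F8; the hindered methyl ester should not react.
- F8 with CH2=CHMgBr at −78 → 0 °C, followed by an inverse quench into cold aqueous acid, rejoins the route at 19.

## Further compounds

F1 | step 14 | (3R)-3-[(ArA-oxy)methyl]-2-ethenyl-4-methoxy-4-oxo-3-[(triethylsilyl)oxy]butanoic acid (C2 epimers) | OC(=O)C(C=C)[C@@](C(=O)OC)(O[Si](CC)(CC)CC)COc1cc(OCOC)c(CC=C(C)C)c(OCOC)c1Br
F2 | step 14 | methyl (2R)-4-chloro-2-[(ArA-oxy)methyl]-3-ethenyl-4-oxo-2-[(triethylsilyl)oxy]butanoate (C3 epimers) | ClC(=O)C(C=C)[C@@](C(=O)OC)(O[Si](CC)(CC)CC)COc1cc(OCOC)c(CC=C(C)C)c(OCOC)c1Br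
F3 | step 12 | methyl (2R)-2-[(ArA-oxy)methyl]-2-[(triethylsilyl)oxy]-4-[(trimethylsilyl)oxy]hexa-3,5-dienoate | C=CC(O[Si](C)(C)C)=C[C@@](C(=O)OC)(O[Si](CC)(CC)CC)COc1cc(OCOC)c(CC=C(C)C)c(OCOC)c1Br
F4 | step 9 | methyl (2R)-2-[(ArA-oxy)methyl]-2-hydroxy-4-oxopentanoate | CC(=O)C[C@@](C(=O)OC)(O)COc1cc(OCOC)c(CC=C(C)C)c(OCOC)c1Br
F5 | step 9 | methyl (2R)-2-[(ArA-oxy)methyl]-4-oxo-2-[(triethylsilyl)oxy]pentanoate | CC(=O)C[C@@](C(=O)OC)(O[Si](CC)(CC)CC)COc1cc(OCOC)c(CC=C(C)C)c(OCOC)c1Br
F6 | step 9 | methyl (2R)-2-[(ArA-oxy)methyl]-6-(dimethylamino)-4-oxo-2-[(triethylsilyl)oxy]hexanoate | CN(C)CCC(=O)C[C@@](C(=O)OC)(O[Si](CC)(CC)CC)COc1cc(OCOC)c(CC=C(C)C)c(OCOC)c1Br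
F7 | step 15 | (2R)-3-(ArA-oxy)-2-[4-hydroxy-2-methoxy-3-(3-methylbut-2-en-1-yl)phenyl]-2-[(triethylsilyl)oxy]propanoic acid | COc1c([C@@](C(=O)O)(O[Si](CC)(CC)CC)COc2cc(OCOC)c(CC=C(C)C)c(OCOC)c2Br)ccc(O)c1CC=C(C)C
F8 | step 11 | methyl (2R)-2-[(ArA-oxy)methyl]-4-[methoxy(methyl)amino]-4-oxo-2-[(triethylsilyl)oxy]butanoate | CON(C)C(=O)C[C@@](C(=O)OC)(O[Si](CC)(CC)CC)COc1cc(OCOC)c(CC=C(C)C)c(OCOC)c1Br
A1 | alternative 1 | (3R)-3,5-dihydroxy-3-[2-hydroxy-4-(methoxymethoxy)-3-(3-methylbut-2-en-1-yl)phenyl]-7-(methoxymethoxy)-6-(3-methylbut-2-en-1-yl)-2,3-dihydro-4H-chromen-4-one | Oc1c([C@@]2(O)COc3cc(OCOC)c(CC=C(C)C)c(O)c3C2=O)ccc(OCOC)c1CC=C(C)C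
A2 | alternative 1 | (3R)-3-hydroxy-7-(methoxymethoxy)-3-{4-(methoxymethoxy)-2-[(2-methylbut-3-en-2-yl)oxy]phenyl}-5-[(2-methylbut-3-en-2-yl)oxy]-2,3-dihydro-4H-chromen-4-one | C=CC(C)(C)Oc1c([C@@]2(O)COc3cc(OCOC)cc(OC(C)(C)C=C)c3C2=O)ccc(OCOC)c1
A3 | alternative 2 | [2-bromo-4,6-dihydroxy-5-(3-methylbut-2-en-1-yl)phenyl]{(4R)-4-[2-methoxy-4-(methoxymethoxy)-3-(3-methylbut-2-en-1-yl)phenyl]-2,2-dimethyl-1,3-dioxolan-4-yl}methanone | COc1c([C@@]2(C(=O)c3c(Br)cc(O)c(CC=C(C)C)c3O)OC(C)(C)OC2)ccc(OCOC)c1CC=C(C)C
A4 | alternative 2 | 3-bromo-1-{(4R)-4-[2-methoxy-4-(methoxymethoxy)-3-(3-methylbut-2-en-1-yl)phenyl]-2,2-dimethyl-1,3-dioxolan-4-yl}prop-2-yn-1-one | COc1c([C@@]2(C(=O)C#CBr)OC(C)(C)OC2)ccc(OCOC)c1CC=C(C)C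
A5 | alternative 2 | 1-methoxy-2-(3-methylbut-2-en-1-yl)-1,3-bis[(trimethylsilyl)oxy]buta-1,3-diene | C=C(O[Si](C)(C)C)C(CC=C(C)C)=C(OC)O[Si](C)(C)C
A6 | alternative 3 | (3R)-3-(methoxymethoxy)-3-[2-methoxy-4-(methoxymethoxy)-3-(3-methylbut-2-en-1-yl)phenyl]-5,7-bis(methoxymethoxy)-6-(3-methylbut-2-en-1-yl)-2,3-dihydro-4H-chromen-4-one | COc1c([C@@]2(OCOC)COc3cc(OCOC)c(CC=C(C)C)c(OCOC)c3C2=O)ccc(OCOC)c1CC=C(C)C
A7 | alternative 3 | 3,5-bis(methoxymethoxy)-4-(3-methylbut-2-en-1-yl)-2-(trimethylsilyl)phenyl trifluoromethanesulfonate | COCOc1cc(OS(=O)(=O)C(F)(F)F)c([Si](C)(C)C)c(OCOC)c1CC=C(C)C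
A8 | alternative 3 | methyl (2R)-3-hydroxy-2-[2-methoxy-4-(methoxymethoxy)-3-(3-methylbut-2-en-1-yl)phenyl]-2-(methoxymethoxy)propanoate | COc1c([C@@](C(=O)OC)(OCOC)CO)ccc(OCOC)c1CC=C(C)C
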